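**Retrosynthetic overview**
1. Target ⇐ epoxidation of the C7=C8 olefin of the 17‑acetoxy triene, steered by C2 through the macrocycle; C17 acetate ⇐ ester; 2,5‑dihydrofuran ⇐ oxa‑Michael/Horner–Wadsworth–Emmons annulation on a 14‑membered α‑hydroxy ketone.
2. 14‑Membered carbocycle ⇐ Claisen ([3,3]) ring expansion of a 2‑methylene 12‑membered cyclic enol ether (forms C13–C14, E‑C11=C12 and the C1 ketone) ⇐ Tebbe methylenation of a 12‑membered lactone ⇐ macrolactonisation.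
3. Seco acid ⇐ two Johnson orthoester Claisen rearrangements (C5–C6 with E‑C3=C4, then C9–C10 with E‑C7=C8), iterated with one‑pot ester reduction/isopropenyl Grignard addition.
4. C2 is bought with methyl (R)‑glycerate; it is the only stereocentre carried through and it controls the oxirane.
5. Ring order: 12‑membered lactone (temporary) → 14‑membered carbocycle → dihydrofuran → oxirane.

Assumption: the target is taken as drawn, i.e. (2S,7S,8S,3E,11E) in cembrane numbering (C1=C15 ring‑fusion olefin, C2 = OCH, C16 = OCH2, C17 = CH2OAc); methyl D‑glycerate is taken as purchasable (otherwise one step from the D‑mannitol‑derived acetonide ester); TBS = tert‑butyldimethylsilyl.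

**Step 1**
Reactants: 1 methyl (R)-2,3-dihydroxypropanoate
Product: 2 methyl (R)-2,3-bis(TBS-oxy)propanoate
Conditions: TBSCl, imidazole, DMF, rt
Reagents that add atoms: tert-butyldimethylsilyl chloride (TBSCl), CC(C)(C)[Si](C)(C)Cl
Why: Silyl ether formation caps both hydroxyls so that the purchased C2 stereocentre is carried on untouched.

**Step 2**
Reactants: 2 methyl (R)-2,3-bis(TBS-oxy)propanoate; 3 isopropenylmagnesium bromide
Product: 5 (3RS,4R)-4,5-bis(TBS-oxy)-2-methylpent-1-en-3-ol, via aldehyde 4 (not isolated)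
Conditions: iBu2AlH, CH2Cl2, −78 °C; then CH2=C(CH3)MgBr, THF, −78 → 0 °C
Reagents that add atoms: isopropenylmagnesium bromide (3), C=C(C)[Mg]Br
Why: Half‑reduction of the α‑silyloxy ester (stable aluminium hemiacetal) followed by Grignard 1,2‑addition gives the 2‑methylallyl carbinol, whose new carbinol centre is an irrelevant mixture because it becomes sp2 in step 3.

**Step 3**
Reactants: 5 (3RS,4R)-4,5-bis(TBS-oxy)-2-methylpent-1-en-3-ol; 6 triethyl orthoacetate
Product: 8 ethyl (4E,6S)-6,7-bis(TBS-oxy)-4-methylhept-4-enoate, via ketene acetal 7 (not isolated)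
Conditions: MeC(OEt)3, EtCO2H (cat.), 140 °C, EtOH distilled off
Reagents that add atoms: triethyl orthoacetate (6), CC(OCC)(OCC)OCC
Why: Johnson orthoester Claisen ([3,3]‑sigmatropic) rearrangement through a chair with the bulky side chain equatorial forms C5–C6 and the E‑C3=C4 olefin (expected >95:5) without touching C2.

**Step 4**
Reactants: 8 ethyl (4E,6S)-6,7-bis(TBS-oxy)-4-methylhept-4-enoate; 3 isopropenylmagnesium bromide
Product: 10 (3RS,6E,8S)-8,9-bis(TBS-oxy)-2,6-dimethylnona-1,6-dien-3-ol, via aldehyde 9 (not isolated)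
Conditions: iBu2AlH, CH2Cl2, −78 °C; then CH2=C(CH3)MgBr, THF, −78 → 0 °C
Reagents that add atoms: isopropenylmagnesium bromide (3), C=C(C)[Mg]Br
Why: One‑pot ester half‑reduction and Grignard addition again installs a 2‑methylallyl carbinol whose configuration (C7) is lost in step 5.

**Step 5**
Reactants: 10 (3RS,6E,8S)-8,9-bis(TBS-oxy)-2,6-dimethylnona-1,6-dien-3-ol; 6 triethyl orthoacetate
Product: 12 ethyl (4E,8E,10S)-10,11-bis(TBS-oxy)-4,8-dimethylundeca-4,8-dienoate, via ketene acetal 11 (not isolated)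
Conditions: MeC(OEt)3, EtCO2H (cat.), 140 °C, EtOH distilled off
Reagents that add atoms: triethyl orthoacetate (6), CC(OCC)(OCC)OCC
Why: A second Johnson orthoester Claisen rearrangement forms C9–C10 and the E‑C7=C8 olefin by the same chair preference.

**Step 6**
Reactants: 12 ethyl (4E,8E,10S)-10,11-bis(TBS-oxy)-4,8-dimethylundeca-4,8-dienoate; 3 isopropenylmagnesium bromide
Product: 14 (3RS,6E,10E,12S)-12,13-bis(TBS-oxy)-2,6,10-trimethyltrideca-1,6,10-trien-3-ol, via aldehyde 13 (not isolated)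
Conditions: iBu2AlH, CH2Cl2, −78 °C; then CH2=C(CH3)MgBr, THF, −78 → 0 °C
Reagents that add atoms: isopropenylmagnesium bromide (3), C=C(C)[Mg]Br
Why: Ester half‑reduction and Grignard addition give the C11 2‑methylallyl carbinol needed for the ring‑expanding Claisen step, C11 being a transient unselective centre.

**Step 7**
Reactants: 14 (3RS,6E,10E,12S)-12,13-bis(TBS-oxy)-2,6,10-trimethyltrideca-1,6,10-trien-3-ol
Product: 15 (2S,3E,7E,11RS)-2-(TBS-oxy)-4,8,12-trimethyltrideca-3,7,12-triene-1,11-diol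
Conditions: HF·pyridine, pyridine, THF, 0 °C
Reagents that add atoms: none
Why: Selective desilylation, the unhindered primary silyl ether being cleaved by buffered HF far faster than the secondary allylic one.

**Step 8**
Reactants: 15 (2S,3E,7E,11RS)-2-(TBS-oxy)-4,8,12-trimethyltrideca-3,7,12-triene-1,11-diol
Product: 17 (2S,3E,7E,11RS)-11-hydroxy-2-(TBS-oxy)-4,8,12-trimethyltrideca-3,7,12-trienoic acid, via aldehyde 16 (not isolated)
Conditions: 2,2,6,6-tetramethylpiperidin-1-oxyl (TEMPO, cat.), PhI(OAc)2, MeCN/H2O, rt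
Reagents that add atoms: water, O
Why: Oxoammonium (TEMPO) oxidation, selective for the primary carbinol over the hindered secondary one, takes C1 to the acid through the aldehyde hydrate under near‑neutral conditions that do not epimerise C2.

**Step 9**
Reactants: 17 (2S,3E,7E,11RS)-11-hydroxy-2-(TBS-oxy)-4,8,12-trimethyltrideca-3,7,12-trienoic acid
Product: 18 (3S,4E,8E,12RS)-3-(TBS-oxy)-5,9-dimethyl-12-(prop-1-en-2-yl)oxacyclododeca-4,8-dien-2-one
Conditions: 2-methyl-6-nitrobenzoic anhydride, 4-(dimethylamino)pyridine, CH2Cl2 (1 mM, slow addition), rt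
Reagents that add atoms: none
Why: Shiina macrolactonisation under high dilution acylates the C11 hydroxyl and closes the 12‑membered lactone at room temperature with C2 retained (both C11 epimers are used).

**Step 10**
Reactants: 18 (3S,4E,8E,12RS)-3-(TBS-oxy)-5,9-dimethyl-12-(prop-1-en-2-yl)oxacyclododeca-4,8-dien-2-one; 19 Tebbe reagent Cp2Ti(μ-CH2)(μ-Cl)AlMe2
Product: 20 (3S,4E,8E,12RS)-3-(TBS-oxy)-5,9-dimethyl-2-methylidene-12-(prop-1-en-2-yl)oxacyclododeca-4,8-diene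
Conditions: Cp2Ti(μ-CH2)(μ-Cl)AlMe2, pyridine (cat.), THF/PhMe, −40 → 0 °C; filtration through basic Al2O3
Reagents that add atoms: Tebbe reagent (19), C[Al](C)C[Ti](Cl)(C1C=CC=C1)C1C=CC=C1
Why: Tebbe methylenation of the lactone carbonyl (non‑basic, so C2 is safe) gives the cyclic 2‑methylene enol ether, i.e. an allyl vinyl ether built into the ring, and supplies C14.

**Step 11**
Reactants: 20 (3S,4E,8E,12RS)-3-(TBS-oxy)-5,9-dimethyl-2-methylidene-12-(prop-1-en-2-yl)oxacyclododeca-4,8-diene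
Product: 21 (2S,3E,7E,11E)-2-(TBS-oxy)-4,8,12-trimethylcyclotetradeca-3,7,11-trien-1-one
Conditions: PhMe, 130 °C, sealed base‑washed tube
Reagents that add atoms: none
Why: Claisen ([3,3]‑sigmatropic) rearrangement with ring expansion (Paquette‑type methylenation/Claisen sequence) through a chair with C10 equatorial forms C13–C14, creates the E‑C11=C12 olefin, erases the C11 centre and leaves the 14‑membered α‑silyloxy ketone.

**Step 12**
Reactants: 21 (2S,3E,7E,11E)-2-(TBS-oxy)-4,8,12-trimethylcyclotetradeca-3,7,11-trien-1-one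
Product: 22 (2S,3E,7E,11E)-2-hydroxy-4,8,12-trimethylcyclotetradeca-3,7,11-trien-1-one
Conditions: Bu4NF, AcOH (1:1), THF, 0 °C
Reagents that add atoms: none
Why: Fluoride desilylation buffered with AcOH frees the C2 hydroxyl without enolising the α‑ketol.

**Step 13**
Reactants: 22 (2S,3E,7E,11E)-2-hydroxy-4,8,12-trimethylcyclotetradeca-3,7,11-trien-1-one; 23 ethyl 2-(diethoxyphosphoryl)prop-2-enoate
Product: 25 ethyl (2S,3E,7E,11E)-2,16-epoxycembra-1(15),3,7,11-tetraen-17-oate, via phosphonate adduct 24 (not isolated)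
Conditions: NaH (1.05 equiv), THF, 0 °C; then 23, 0 °C → rt
Reagents that add atoms: ethyl 2-(diethoxyphosphoryl)prop-2-enoate (23), C=C(C(=O)OCC)P(=O)(OCC)OCC
Why: Tandem oxa‑Michael addition/intramolecular Horner–Wadsworth–Emmons olefination, in which the C2 alkoxide adds to the vinylphosphonate and the phosphonate carbanion closes onto the adjacent C1 ketone, builds the 2,5‑dihydrofuran with its tetrasubstituted olefin and retains C2.

**Step 14**
Reactants: 25 ethyl (2S,3E,7E,11E)-2,16-epoxycembra-1(15),3,7,11-tetraen-17-oate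
Product: 26 (2S,3E,7E,11E)-2,16-epoxycembra-1(15),3,7,11-tetraen-17-ol
Conditions: iBu2AlH (2.2 equiv), CH2Cl2, −78 °C
Reagents that add atoms: none
Why: 1,2‑Hydride reduction of the conjugated ester gives the primary allylic alcohol at C17.

**Step 15**
Reactants: 26 (2S,3E,7E,11E)-2,16-epoxycembra-1(15),3,7,11-tetraen-17-ol
Product: 27 (2S,3E,7E,11E)-2,16-epoxycembra-1(15),3,7,11-tetraen-17-yl acetate
Conditions: Ac2O, pyridine, 4-(dimethylamino)pyridine (cat.), CH2Cl2, 0 °C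
Reagents that add atoms: acetic anhydride, CC(=O)OC(C)=O
Why: Acylation of the primary alcohol, done before the oxidation so that no free hydroxyl can direct the peracid to the C1=C15 olefin.

**Step 16**
Reactants: 27 (2S,3E,7E,11E)-2,16-epoxycembra-1(15),3,7,11-tetraen-17-yl acetate
Product: 28 (2S,7S,8S,3E,11E)-2,16:7,8-diepoxycembra-1(15),3,11-trien-17-yl acetate (CNP0140293.1)
Conditions: 3-chloroperbenzoic acid (1.0 equiv), NaHCO3, CH2Cl2, −20 → 0 °C
Reagents that add atoms: 3-chloroperbenzoic acid (mCPBA), OOC(=O)c1cccc(Cl)c1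
Why: Prilezhaev epoxidation under macrocyclic peripheral‑attack control, in which C1=C15 and C3=C4 are deactivated by allylic oxygens and the peracid is expected to add syn to the exposed face of E‑C7=C8 in the conformation fixed by the C2‑anchored dihydrofuran, setting 7S,8S with the trans relationship kept; this selectivity is untested, the 11,12‑epoxide is the expected by‑product and is removed by chromatography.

**Compound list**
1 | methyl (R)-2,3-dihydroxypropanoate (methyl D-glycerate) | COC(=O)[C@@H](CO)O | starting material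
2 | methyl (R)-2,3-bis(TBS-oxy)propanoate | COC(=O)[C@@H](CO[Si](C)(C)C(C)(C)C)O[Si](C)(C)C(C)(C)C | intermediate
3 | isopropenylmagnesium bromide | C=C(C)[Mg]Br | starting material
4 | (R)-2,3-bis(TBS-oxy)propanal | O=C[C@@H](CO[Si](C)(C)C(C)(C)C)O[Si](C)(C)C(C)(C)C | intermediate (not isolated)
5 | (3RS,4R)-4,5-bis(TBS-oxy)-2-methylpent-1-en-3-ol | CC(=C)C(O)[C@@H](CO[Si](C)(C)C(C)(C)C)O[Si](C)(C)C(C)(C)C | intermediate
6 | triethyl orthoacetate | CC(OCC)(OCC)OCC | starting material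
7 | (3RS,4R)-3-[(1-ethoxyethenyl)oxy]-4,5-bis(TBS-oxy)-2-methylpent-1-ene | C=C(OCC)OC(C(C)=C)[C@@H](CO[Si](C)(C)C(C)(C)C)O[Si](C)(C)C(C)(C)C | intermediate (not isolated)
8 | ethyl (4E,6S)-6,7-bis(TBS-oxy)-4-methylhept-4-enoate | CCOC(=O)CC/C(C)=C/[C@@H](CO[Si](C)(C)C(C)(C)C)O[Si](C)(C)C(C)(C)C | intermediate
9 | (4E,6S)-6,7-bis(TBS-oxy)-4-methylhept-4-enal | O=CCC/C(C)=C/[C@@H](CO[Si](C)(C)C(C)(C)C)O[Si](C)(C)C(C)(C)C | intermediate (not isolated)
10 | (3RS,6E,8S)-8,9-bis(TBS-oxy)-2,6-dimethylnona-1,6-dien-3-ol | CC(=C)C(O)CC/C(C)=C/[C@@H](CO[Si](C)(C)C(C)(C)C)O[Si](C)(C)C(C)(C)C | intermediate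
11 | (3RS,6E,8S)-3-[(1-ethoxyethenyl)oxy]-8,9-bis(TBS-oxy)-2,6-dimethylnona-1,6-diene | C=C(OCC)OC(C(C)=C)CC/C(C)=C/[C@@H](CO[Si](C)(C)C(C)(C)C)O[Si](C)(C)C(C)(C)C | intermediate (not isolated)
12 | ethyl (4E,8E,10S)-10,11-bis(TBS-oxy)-4,8-dimethylundeca-4,8-dienoate | CCOC(=O)CC/C(C)=C/CC/C(C)=C/[C@@H](CO[Si](C)(C)C(C)(C)C)O[Si](C)(C)C(C)(C)C | intermediate
13 | (4E,8E,10S)-10,11-bis(TBS-oxy)-4,8-dimethylundeca-4,8-dienal | O=CCC/C(C)=C/CC/C(C)=C/[C@@H](CO[Si](C)(C)C(C)(C)C)O[Si](C)(C)C(C)(C)C | intermediate (not isolated)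
14 | (3RS,6E,10E,12S)-12,13-bis(TBS-oxy)-2,6,10-trimethyltrideca-1,6,10-trien-3-ol | CC(=C)C(O)CC/C(C)=C/CC/C(C)=C/[C@@H](CO[Si](C)(C)C(C)(C)C)O[Si](C)(C)C(C)(C)C | intermediate
15 | (2S,3E,7E,11RS)-2-(TBS-oxy)-4,8,12-trimethyltrideca-3,7,12-triene-1,11-diol | CC(=C)C(O)CC/C(C)=C/CC/C(C)=C/[C@@H](CO)O[Si](C)(C)C(C)(C)C | intermediate
16 | (2S,3E,7E,11RS)-11-hydroxy-2-(TBS-oxy)-4,8,12-trimethyltrideca-3,7,12-trienal | CC(=C)C(O)CC/C(C)=C/CC/C(C)=C/[C@@H](C=O)O[Si](C)(C)C(C)(C)C | intermediate (not isolated)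
17 | (2S,3E,7E,11RS)-11-hydroxy-2-(TBS-oxy)-4,8,12-trimethyltrideca-3,7,12-trienoic acid | CC(=C)C(O)CC/C(C)=C/CC/C(C)=C/[C@@H](C(=O)O)O[Si](C)(C)C(C)(C)C | intermediate
18 | (3S,4E,8E,12RS)-3-(TBS-oxy)-5,9-dimethyl-12-(prop-1-en-2-yl)oxacyclododeca-4,8-dien-2-one | O=C1OC(C(C)=C)CC/C(C)=C/CC/C(C)=C/[C@@H]1O[Si](C)(C)C(C)(C)C | intermediate
19 | Tebbe reagent Cp2Ti(μ-CH2)(μ-Cl)AlMe2 | C[Al](C)C[Ti](Cl)(C1C=CC=C1)C1C=CC=C1 | starting material
20 | (3S,4E,8E,12RS)-3-(TBS-oxy)-5,9-dimethyl-2-methylidene-12-(prop-1-en-2-yl)oxacyclododeca-4,8-diene | C=C1OC(C(C)=C)CC/C(C)=C/CC/C(C)=C/[C@@H]1O[Si](C)(C)C(C)(C)C | intermediate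
21 | (2S,3E,7E,11E)-2-(TBS-oxy)-4,8,12-trimethylcyclotetradeca-3,7,11-trien-1-one | O=C1CC/C(C)=C/CC/C(C)=C/CC/C(C)=C/[C@@H]1O[Si](C)(C)C(C)(C)C | intermediate
22 | (2S,3E,7E,11E)-2-hydroxy-4,8,12-trimethylcyclotetradeca-3,7,11-trien-1-one | O=C1CC/C(C)=C/CC/C(C)=C/CC/C(C)=C/[C@@H]1O | intermediate
23 | ethyl 2-(diethoxyphosphoryl)prop-2-enoate | C=C(C(=O)OCC)P(=O)(OCC)OCC | starting material
24 | ethyl 2-(diethoxyphosphoryl)-3-{[(1S,2E,6E,10E)-3,7,11-trimethyl-14-oxocyclotetradeca-2,6,10-trien-1-yl]oxy}propanoate | O=C1CC/C(C)=C/CC/C(C)=C/CC/C(C)=C/[C@@H]1OCC(C(=O)OCC)P(=O)(OCC)OCC | intermediate (not isolated)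
25 | ethyl (2S,3E,7E,11E)-2,16-epoxycembra-1(15),3,7,11-tetraen-17-oate | CCOC(=O)C1=C2CC/C(C)=C/CC/C(C)=C/CC/C(C)=C/[C@@H]2OC1 | intermediate
26 | (2S,3E,7E,11E)-2,16-epoxycembra-1(15),3,7,11-tetraen-17-ol | OCC1=C2CC/C(C)=C/CC/C(C)=C/CC/C(C)=C/[C@@H]2OC1 | intermediate
27 | (2S,3E,7E,11E)-2,16-epoxycembra-1(15),3,7,11-tetraen-17-yl acetate | CC(=O)OCC1=C2CC/C(C)=C/CC/C(C)=C/CC/C(C)=C/[C@@H]2OC1 | intermediate
28 | (2S,7S,8S,3E,11E)-2,16:7,8-diepoxycembra-1(15),3,11-trien-17-yl acetate (CNP0140293.1) | CC(=O)OCC1=C2CC/C(C)=C/CC[C@]3(C)O[C@H]3CC/C(C)=C/[C@@H]2OC1 | target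

**Totals**
Total step count: 16. Longest linear sequence: 16 steps (from 1; the route is fully linear).

**Three steps most likely to fail, each with a fallback**

Step 16 (regio‑ and face‑selectivity of the late epoxidation; C11=C12 is electronically similar to C7=C8). The fallback sets out from lactone 18 and comes back at target 28. 3‑Chloroperbenzoic acid (NaHCO3, CH2Cl2, 0 °C) is applied to 18, where C7=C8 is the only unhindered electron‑rich olefin (C3=C4 carries the allylic silyl ether; the isopropenyl group is 1,1‑disubstituted and allylic to the ester oxygen), giving epoxy lactone F6. Steps 10 to 15 are then run on the epoxide: Tebbe methylenation to epoxy enol ether F7; Claisen ring expansion to epoxy ketone F8, where the 7S,8S isomer is separated from the 7R,8R isomer (C11 no longer exists); Bu4NF/AcOH to epoxy hydroxy ketone F9; annulation with 23 to epoxy ester F10; iBu2AlH to epoxy alcohol F11; and Ac2O/pyridine to 28.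

Step 11 (geometry and efficiency of the transannular Claisen ring expansion). The fallback sets out from seco acid 17 and comes back at ketone 21, bypassing steps 9 to 11 with an enolate alkylation. MeLi (3.3 equiv, Et2O, −78 → 0 °C) converts the acid into methyl ketone F1, whose methyl carbon becomes C14. PBr3 (pyridine cat., Et2O, −10 °C) converts the 2‑methylallyl carbinol with allylic transposition into the primary (E)‑allylic bromide F2. LiN(SiMe3)2 (THF, −78 → 0 °C, 1 mM) forms the kinetic methyl enolate, which closes the 14‑membered ring by C13–C14 alkylation to give 21.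

Step 13 (possible epimerisation or α‑ketol isomerisation of 22 under basic annulation). The fallback sets out from silyl ketone 21 and comes back at acetate 27, so that no carbonyl ever sits next to a free C2 hydroxyl. Tebbe methylenation (Cp2Ti(μ-CH2)(μ-Cl)AlMe2, THF, −40 → 0 °C) gives exocyclic olefin F3. Bu4NF (THF, 0 °C) gives bis‑allylic alcohol F4. O‑Alkylation with 2‑(bromomethyl)prop‑2‑en‑1‑yl acetate (CC(=O)OCC(=C)CBr; Ag2O, CH2Cl2, rt) gives diallyl ether F5. Ring‑closing metathesis with second‑generation Grubbs catalyst (H2IMes)(PCy3)Cl2Ru=CHPh (PhMe, 80 °C) joins the two 1,1‑disubstituted olefins into the tetrasubstituted dihydrofuran olefin and delivers 27 directly.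

**Further compounds**
F1 | step 11 | (3S,4E,8E,12RS)-12-hydroxy-3-(TBS-oxy)-5,9,13-trimethyltetradeca-4,8,13-trien-2-one | CC(=C)C(O)CC/C(C)=C/CC/C(C)=C/[C@@H](C(C)=O)O[Si](C)(C)C(C)(C)C
F2 | step 11 | (3S,4E,8E,12E)-14-bromo-3-(TBS-oxy)-5,9,13-trimethyltetradeca-4,8,12-trien-2-one | BrC/C(C)=C/CC/C(C)=C/CC/C(C)=C/[C@@H](C(C)=O)O[Si](C)(C)C(C)(C)C
F3 | step 13 | tert-butyl(dimethyl){[(1S,2E,6E,10E)-3,7,11-trimethyl-14-methylidenecyclotetradeca-2,6,10-trien-1-yl]oxy}silane | C=C1CC/C(C)=C/CC/C(C)=C/CC/C(C)=C/[C@@H]1O[Si](C)(C)C(C)(C)C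
F4 | step 13 | (1S,2E,6E,10E)-3,7,11-trimethyl-14-methylidenecyclotetradeca-2,6,10-trien-1-ol | C=C1CC/C(C)=C/CC/C(C)=C/CC/C(C)=C/[C@@H]1O
F5 | step 13 | 2-({[(1S,2E,6E,10E)-3,7,11-trimethyl-14-methylidenecyclotetradeca-2,6,10-trien-1-yl]oxy}methyl)prop-2-en-1-yl acetate | C=C1CC/C(C)=C/CC/C(C)=C/CC/C(C)=C/[C@@H]1OCC(=C)COC(C)=O
F6 | step 16 | (3S,4E,8S,9S,12RS)-8,9-epoxy-3-(TBS-oxy)-5,9-dimethyl-12-(prop-1-en-2-yl)oxacyclododec-4-en-2-one | O=C1OC(C(C)=C)CC[C@]2(C)O[C@H]2CC/C(C)=C/[C@@H]1O[Si](C)(C)C(C)(C)C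
F7 | step 16 | (3S,4E,8S,9S,12RS)-8,9-epoxy-3-(TBS-oxy)-5,9-dimethyl-2-methylidene-12-(prop-1-en-2-yl)oxacyclododec-4-ene | C=C1OC(C(C)=C)CC[C@]2(C)O[C@H]2CC/C(C)=C/[C@@H]1O[Si](C)(C)C(C)(C)C
F8 | step 16 | (2S,3E,7S,8S,11E)-7,8-epoxy-2-(TBS-oxy)-4,8,12-trimethylcyclotetradeca-3,11-dien-1-one | O=C1CC/C(C)=C/CC[C@]2(C)O[C@H]2CC/C(C)=C/[C@@H]1O[Si](C)(C)C(C)(C)C
F9 | step 16 | (2S,3E,7S,8S,11E)-7,8-epoxy-2-hydroxy-4,8,12-trimethylcyclotetradeca-3,11-dien-1-one | O=C1CC/C(C)=C/CC[C@]2(C)O[C@H]2CC/C(C)=C/[C@@H]1O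
F10 | step 16 | ethyl (2S,7S,8S,3E,11E)-2,16:7,8-diepoxycembra-1(15),3,11-trien-17-oate | CCOC(=O)C1=C2CC/C(C)=C/CC[C@]3(C)O[C@H]3CC/C(C)=C/[C@@H]2OC1
F11 | step 16 | (2S,7S,8S,3E,11E)-2,16:7,8-diepoxycembra-1(15),3,11-trien-17-ol | OCC1=C2CC/C(C)=C/CC[C@]3(C)O[C@H]3CC/C(C)=C/[C@@H]2OC1
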